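If J holds still once Q has gone, then whatever destroys J needs Q in solution.

the same everywhere: Z 2.4 mM
- summer: Q 0.96 M; temperature 20 °C; run made earlier
- dusk: Q 0.96 M; temperature 55 °C; run made earlier
- Saturday's: Q 2.4 M; at 25 °C until 30 h, from then on at 85 °C; time 6.0 d
- Thursday's: Q 0.80 M; at 85 °C throughout; time 6.0 d
summer run (percent of the Q charged)

| time / d | J / % | Q / % |
|---|---|---|
| 0.333 | 34 | 0 |
| 0.500 | 41 | 0 |
| 0.833 | 47 | 0 |
| 1.67 | 47 | 0 |
| 2.50 | 47 | 0 |
| 4.00 | 45 | 0 |

dusk run (percent of the Q charged)

| time / h | J / % | Q / % |
|---|---|---|
| 2.00 | 16 | 62 |
| 2.50 | 17 | 48 |
| 5.00 | 24 | 3 |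
| 10.0 | 26 | 0 |
| 15.0 | 25 | 2 |
| 20.0 | 23 | 0 |

(standard deviation of a reading: 1.5 percentage points)
* which one finishes higher in amount of J, in percent of the Q charged ("neither" within 2 percentage points) (Saturday's / Thursday's / neither)
* amount of J at the end, in percent of the Q charged, Saturday's
* amount of J at the end, in percent of the Q charged, Thursday's
- Q is a solid; its amount is given per volume of the solution
- at the start none of Q is in solution
- what has only dissolved of Q counts as not reacted

The readings say it does hold still: the summer run goes from 47% to 45% and the dusk run from 26% to 23%, against a scatter of 1.5 percentage points. So I suppose that Z makes J from dissolved Q, and that J is lost by meeting dissolved Q, one with one. Both steps feed on the same dissolved Q, so its amount cancels. The share of used Q that ends as J is then the gap between a balance fraction and J, divided by their sum; at that balance fraction of the charge, J is lost as fast as it is made.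

I replace J in that share by its mean, the middle between nothing and its end value. The end values then give a mean figure for that fraction, 65.2% in the summer run and 22.1% in the dusk run. This is a fitted figure of my reckoning and not the balance fraction itself: the dusk figure lies below the reading of 26% it came from.

At the pace of Q in the dusk run, Saturday's charge is used after 12.7 h, earlier than the change of temperature, so I reckon that flask at 25 °C. I take the logarithm of the mean figure as straight in temperature, and a fixed amount of J means a smaller fraction of a larger charge. Saturday's then has 22.3% as its mean figure, the stand-in for a selectivity factor that gives the end value of J when J in the share is taken at its mean. Thursday's has 10.5%. Solving the same share for the end value, I expect 26.2% for Saturday's and 15.4% for Thursday's.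

The forecast differs: neither, with 1% for Saturday's and 0% for Thursday's, because “both flasks end near zero”.

The flask gives Saturday's: 23.1% for Saturday's, 17.0% for Thursday's.

    D + Z → G (k = 1.20 M⁻¹ min⁻¹, Ea = 56.0 kJ mol⁻¹)
    G → Z + J (k = 23.0 min⁻¹, Ea = 66.0 kJ mol⁻¹)
    Q ⇌ D, rate k3*(cs3 - [D]) while solid is left; crystals form when [D] > cs3 (solubility = 2.00 M, k = 0.00160 min⁻¹)
    D + J → L (k = 0.00460 M⁻¹ min⁻¹, Ea = 78.0 kJ mol⁻¹)
    (constants at 25 °C)

Taking away the turning of D + J into L lifts Saturday's from 23.1% to 100%, so that step is what holds J down. Read back through the mean, Saturday's result gives a mean figure of 18.5%, lower than my 22.3%. The mean figure goes with Z, so the neighbour flask with 0.0096 M of Z has 74.2%, which reckons to 49.8%, and that flask stands at 54.4%.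

The earlier runs and the new flask are calculated for substances that don't exist, noise included.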